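Remark on the chemistry: the side chain of the cyclocarbonylation substrate is carried as a diethyl acetal (same carbon skeleton, same bonds formed in the key step) instead of a silyl ether, because a free 2‑hydroxyethyl group beside the aryl lactone would be expected to translactonise to a γ‑butyrolactone. The alkene geometry and all configurations were re‑derived and are consistent: Z alkene gives the 3,4‑cis lactone, and the target is 3S,3'S,4R,4'R.

## Structural features

The target is a dimer of two 4‑(4‑hydroxyphenyl)‑3,4‑dihydrocoumarins joined only through the C3–C3' single bond. The unprimed half has a phloroglucinol‑type ring A (OH at C5 and C7); the primed half has a fully oxygenated ring B (OH at C5', C6', C7' and C8'). The four stereocentres C4, C3, C3' and C4' are contiguous (4R,3S,3'S,4'R), and in each lactone the C4 aryl group and the C3 substituent are cis. Both lactones are aryl esters and therefore acyl donors, and C3–H and C3'–H lie α to a carbonyl, so base can epimerise them towards the trans arrangement. The eight free phenols, above all the pentaoxygenated ring B, are sensitive to air, so they are carried as methyl ethers to the last step. The real difficulty is the contiguous tetrad: two cis relationships and the correct relative sense across C3–C3', beside crowded di‑ortho‑substituted aryl groups at C4 and C4'. The key step exploits the ring A lactone, in which the carbonyl carbon C2 lies between O1 (on C8a of ring A) and C3 while H3 and H4 are cis. C2 can therefore be inserted as carbon monoxide between the ring A phenol and C3 of a Z alkene C3=C4, with hydrogen and acyl added syn across that bond. The ring B lactone is then closed with the complementary polarity, a nucleophilic C3' (enolate) and an electrophilic C4' (ortho‑quinone methide).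

## Logic of the disconnections

23 is traced to 22 by cutting eight O–CH3 bonds. Methyl ethers are the only phenol protection that survives every earlier step, and their removal is kept for the end because the free polyphenol is the most fragile compound of the route. The forward step must cleave eight ethers without opening the lactones for good and without touching C3 or C3'.

22 is cut at C3'–C4' and O1'–C2' into 14 and 20 (the latter reacting through 21). C3' is α to a carbonyl and C4' is the benzylic terminus of a quinone methide, so the cut follows the natural polarity. It removes the pentaoxygenated half as an achiral piece and leaves a chiral partner with only two stereocentres. The forward step must give the cis ring and the correct absolute sense beside the existing C3 centre, with a base too weak to epimerise C3.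

14 is traced through 13 and 12 to 11 by functional group changes on the two‑carbon arm (aryl ester C–O, carboxyl oxygen, acetal). The arm carbon that becomes C2' is held at the aldehyde level as an acetal, so no hydroxyl group ever stands γ to the aryl lactone. The forward steps must be mild towards the lactone and C3.

11 is cut at C2–C3 and C2–O1 (loss of CO) and at C4–H, giving 10. This converts a lactone with two stereocentres into an achiral alkene whose geometry encodes the relative configuration. The forward step must place the acyl group at C3, add syn without isomerising the alkene, and select one alkene face.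

10 is traced through 9 to 5 and 8 by cutting O–Si and the C4–C4a aryl–alkenyl bond. Cross‑coupling of an alkenyl boronate proceeds with retention, and the ring A aryl must enter second because the remaining boron is the one cis to the chain. The forward steps must achieve a hindered coupling and unmask the phenol without acid.

5 is cut at the C4–anisyl bond into 3 and 4. Of the two geminal boron groups the one trans to the chain reacts first, so the geometry is set by the order of the two couplings. The forward step must stop cleanly after one coupling.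

3 is traced through 2 to 1 by cutting the C3=C4 double bond (aldehyde carbon C3, gem‑diboryl carbanion C4) and by an oxidation level change. This reaches a commercial three‑carbon acetal alcohol. The forward step must tolerate a base‑sensitive β‑alkoxy aldehyde.

8 is traced through 7 to 6 by cutting O–Si and C–I. The forward iodination must select the position ortho to the hydroxyl.

20 is cut at C4'–C4a' and C4'–S into 18 and 19, and 18 at C8a'–O into 15. Only one ring position of 18 carries hydrogen, so the substitution has no regiochemical choice, and the sulfinate installed is the leaving group that later releases 21.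

## Other disconnections considered

Alternative 1: The cut is at C3–C4 and O1–C2 of the unprimed lactone, so ring A is attached last. In the forward step a chiral triazolium‑derived carbene converts 4‑nitrophenyl 2‑[(3R,4R)‑5,6,7,8‑tetramethoxy‑4‑(4‑methoxyphenyl)‑2‑oxo‑3,4‑dihydro‑2H‑chromen‑3‑yl]acetate A2 into its azolium enolate. This adds endo to the ring A ortho‑quinone methide A4, released by base from sulfone A3, and O‑acylation closes the lactone to the octamethyl ether A1, which is the same compound as 22.
- In favour: the reaction type is established, the route is convergent, and A2 could itself come from the same annulation on ring B, so two annulations and one deprotection would reach 23.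
- Against: each annulation must impose its sense beside existing centres, the exocyclic carbon of A4 is crowded by the C5 methoxy group, and the base‑sensitivity of C3 is met twice.
- Comparison: on precedent and step economy this alternative is the better plan; on cis control of ring A the two are equal (endo approach there, alkene geometry here). The chosen route keeps it as the fallback for the key step. Its own merits are that the relative configuration of the ring A half is fixed by an isolable Z alkene rather than by a transition‑state preference, and that C2 comes from carbon monoxide with no stoichiometric waste.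

Alternative 2: The cut is inside ring A (C8a–C4a, C5–C6 and C8–C8a), so the arene is grown from a propargylic stereocentre. In the forward step 3‑ethoxycyclobut‑2‑en‑1‑one A7 is heated with the ynol ether trimethyl (3R)‑5‑ethoxy‑3‑(4‑methoxyphenyl)pent‑4‑yne‑1,2,2‑tricarboxylate A6. Ring opening to a vinylketene, [2+2] cycloaddition, a second ring opening and 6π‑electrocyclisation should give trimethyl (3R)‑3‑(2,4‑diethoxy‑6‑hydroxyphenyl)‑3‑(4‑methoxyphenyl)propane‑1,2,2‑tricarboxylate A5.
- In favour: the phenol appears free exactly at C8a with no protecting group and no regiochemical choice, and C4 is fixed before the ring exists; on these two points it is better than the iodination, silylation and desilylation of the chosen route.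
- Against: the key step creates no stereocentre. C3 in A5 is a malonate carbon whose configuration would be set later by protonation after loss of one ester, which is expected to favour trans. A6 has an acidic propargylic hydrogen that may isomerise to an allene on heating, and the ring B half is not addressed.
- Comparison: mechanistically it is a thermal pericyclic cascade without a metal and is well established as a reaction type, whereas the chosen key step is not. It gives no control of the C3/C4 cis relationship and would be several steps longer.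

Alternative 3: The cut is in ring B (C5'–C4a'), so the oxygenated arene is built from a four‑membered ring. In the forward step 4‑hydroxy‑2,3‑dimethoxy‑4‑[(3aR,4R,7aS)‑4‑(4‑methoxyphenyl)‑3,3a,4,7a‑tetrahydro‑2H‑furo[2,3‑b]pyran‑6‑yl]cyclobut‑2‑en‑1‑one A9 is heated. Ring opening to a dienylketene, 6π‑electrocyclisation and tautomerisation (a Moore rearrangement) should give (3aR,4R,9aS)‑6,7‑dimethoxy‑4‑(4‑methoxyphenyl)‑2,3,3a,9a‑tetrahydro‑4H‑furo[2,3‑b]chromene‑5,8‑diol A8.
- In favour: ring B is assembled with every oxygen in place and the crowded C4'–C4a' bond already present. This is equal to the chosen route in regiochemical certainty and better in avoiding an intermolecular substitution at a hindered position.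
- Against: the lithiated bicyclic enol acetal needed for A9 carries two stereocentres and would take many steps. A8 is an air‑sensitive hydroquinone that must be methylated. Turning its acetal carbon into the lactone carbonyl releases a 2‑hydroxyethyl arm beside an aryl lactone, the translactonisation hazard that the acetal arm of the chosen route avoids. The ring A half would still need an annulation as in Alternative 1.
- Comparison: it solves a problem (regiochemistry of ring B) that step 13 of the chosen route does not have, at a much higher step count; mechanistically it is reliable and needs no catalyst.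

Key step: step 8

## Route

Step 1
Reactants: 1 3,3-diethoxypropan-1-ol
Product: 2 3,3-diethoxypropanal
Conditions: (COCl)2, DMSO, CH2Cl2, −78 °C; Et3N, −78 °C → 0 °C
Reagents that add atoms: none
Why: Swern oxidation; the cold, base‑terminated conditions avoid the acid that would cleave the acetal or eliminate ethanol from the β‑alkoxy aldehyde, which is used without storage.

Step 2
Reactants: 2 3,3-diethoxypropanal
Product: 3 2,2'-(4,4-diethoxybut-1-ene-1,1-diyl)bis(4,4,5,5-tetramethyl-1,3,2-dioxaborolane)
Conditions: HC(Bpin)3, lithium 2,2,6,6-tetramethylpiperidide, THF, 0 °C; then 2, −78 °C → rt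
Reagents that add atoms: tris(4,4,5,5-tetramethyl-1,3,2-dioxaborolan-2-yl)methane, CC1(C)OB(OC1(C)C)C(B1OC(C)(C)C(C)(C)O1)B1OC(C)(C)C(C)(C)O1
Why: Boron–Wittig olefination; the stabilised tris(boryl)methyl anion adds to the aldehyde and syn B–O elimination gives the 1,1‑diborylalkene, with no geometry to control because the geminal groups are identical.

Step 3
Reactants: 3 2,2'-(4,4-diethoxybut-1-ene-1,1-diyl)bis(4,4,5,5-tetramethyl-1,3,2-dioxaborolane); 4 1-bromo-4-methoxybenzene
Product: 5 (E)-2-[4,4-diethoxy-1-(4-methoxyphenyl)but-1-en-1-yl]-4,4,5,5-tetramethyl-1,3,2-dioxaborolane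
Conditions: Pd(PtBu3)2 (5 mol %), KOH (3 M aq.), THF, rt, 1.0 equiv of 4
Reagents that add atoms: none
Why: Suzuki–Miyaura coupling; the boryl group trans to the alkyl chain is the less hindered and transmetalates first, so one equivalent of bromide should place the anisyl group trans to the chain and leave the cis boryl group for step 6.

Step 4
Reactants: 6 3,5-dimethoxyphenol
Product: 7 2-iodo-3,5-dimethoxyphenol
Conditions: N-iodosuccinimide (1.0 equiv), CH2Cl2, −20 °C
Reagents that add atoms: N-iodosuccinimide, O=C1CCC(=O)N1I
Why: Electrophilic aromatic iodination; C2 is activated by all three oxygens and is less flanked than C4 between two methoxy groups, and low temperature with one equivalent limits di‑iodination; any 4‑iodo isomer is removed by chromatography.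

Step 5
Reactants: 7 2-iodo-3,5-dimethoxyphenol
Product: 8 (2-iodo-3,5-dimethoxyphenoxy)tri(propan-2-yl)silane
Conditions: iPr3SiCl, imidazole, DMF, rt
Reagents that add atoms: chlorotri(propan-2-yl)silane, CC(C)[Si](Cl)(C(C)C)C(C)C
Why: Silylation of the phenol; the triisopropylsilyl ether should survive aqueous phosphate in step 6 and can be removed by fluoride without acid.

Step 6
Reactants: 5 (E)-2-[4,4-diethoxy-1-(4-methoxyphenyl)but-1-en-1-yl]-4,4,5,5-tetramethyl-1,3,2-dioxaborolane; 8 (2-iodo-3,5-dimethoxyphenoxy)tri(propan-2-yl)silane
Product: 9 (Z)-{2-[4,4-diethoxy-1-(4-methoxyphenyl)but-1-en-1-yl]-3,5-dimethoxyphenoxy}tri(propan-2-yl)silane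
Conditions: Pd(OAc)2 (5 mol %), SPhos (10 mol %), K3PO4, toluene/H2O, 80 °C
Reagents that add atoms: none
Why: Suzuki–Miyaura coupling with retention at the alkenyl carbon, so ring A ends cis to the chain (Z); a dialkylbiarylphosphine is chosen for the di‑ortho‑substituted, electron‑rich iodide and the hindered boronate.

Step 7
Reactants: 9 (Z)-{2-[4,4-diethoxy-1-(4-methoxyphenyl)but-1-en-1-yl]-3,5-dimethoxyphenoxy}tri(propan-2-yl)silane
Product: 10 (Z)-2-[4,4-diethoxy-1-(4-methoxyphenyl)but-1-en-1-yl]-3,5-dimethoxyphenol
Conditions: Bu4NF, AcOH (1 equiv), THF, 0 °C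
Reagents that add atoms: none
Why: Fluoride desilylation of an aryl silyl ether; the buffered, non‑acidic medium leaves the acetal intact and avoids protonation of the electron‑rich diaryl alkene, which would scramble its geometry.

Step 8
Reactants: 10 (Z)-2-[4,4-diethoxy-1-(4-methoxyphenyl)but-1-en-1-yl]-3,5-dimethoxyphenol
Product: 11 (3R,4R)-3-(2,2-diethoxyethyl)-5,7-dimethoxy-4-(4-methoxyphenyl)-3,4-dihydro-2H-chromen-2-one
Conditions: Pd(OAc)2 (5 mol %), (R,R)-DIOP (7.5 mol %), CO (30 bar), H2 (5 bar), toluene, 90 °C
Reagents that add atoms: carbon monoxide, [C-]#[O+]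
Why: Proposed new method: zerovalent palladium formed from Pd(OAc)2 and the bisphosphine is converted by H2 and the phenol into a divalent palladium hydride which, held by the ortho phenol(ate), adds syn across C3=C4 with hydrogen to the diaryl carbon C4 and palladium to the less hindered C3; CO then inserts into the C3–Pd bond with retention and the phenol oxygen attacks the acyl palladium, releasing the lactone and regenerating the hydride. The closest known reaction type is the palladium/bisphosphine cyclocarbonylation of 2‑vinyl‑ and 2‑isopropenylphenols (and, with chiral bisphosphines, of 2‑vinylanilines) to six‑membered lactones and lactams; the extension to a trisubstituted 1,1‑diarylalkene with enantiocontrol is the untested part. The ring closes by intramolecular acyl substitution, a 6‑exo‑trig attack of O1 on the acyl carbon, equivalent to C–O reductive elimination from a seven‑membered aryloxy acyl palladacycle. C4 is set in the hydropalladation and its absolute sense by the alkene face that the DIOP‑bound metal selects; if the sense proves opposite the antipodal ligand is used. C3 is set in the same event relative to C4, because syn addition to the Z alkene (ring A aryl cis to the chain) places the anisyl group and the side chain cis on the new ring, and insertion with retention preserves this. The step needs the acyl group at C3 rather than a quaternary acyl at C4 (which would lead to a benzofuranone), and the two aryl groups on C4 enforce this sterically. It also needs hydropalladation to be effectively irreversible so that neither the geometry nor the position of the double bond is scrambled before insertion; high CO pressure and the absence of strong acid (which would protonate the alkene and open the acetal) serve this.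

Step 9
Reactants: 11 (3R,4R)-3-(2,2-diethoxyethyl)-5,7-dimethoxy-4-(4-methoxyphenyl)-3,4-dihydro-2H-chromen-2-one
Product: 12 2-[(3R,4R)-5,7-dimethoxy-4-(4-methoxyphenyl)-2-oxo-3,4-dihydro-2H-chromen-3-yl]acetaldehyde
Conditions: pyridinium p-toluenesulfonate (cat.), acetone/H2O, 50 °C
Reagents that add atoms: water, O
Why: Acid‑catalysed acetal hydrolysis; the aryl lactone tolerates mild aqueous acid, C3 is not enolised, and no free alcohol is ever formed beside the lactone.

Step 10
Reactants: 12 2-[(3R,4R)-5,7-dimethoxy-4-(4-methoxyphenyl)-2-oxo-3,4-dihydro-2H-chromen-3-yl]acetaldehyde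
Product: 13 2-[(3R,4R)-5,7-dimethoxy-4-(4-methoxyphenyl)-2-oxo-3,4-dihydro-2H-chromen-3-yl]acetic acid
Conditions: NaClO2, NaH2PO4, 2-methylbut-2-ene, t-BuOH/H2O, 0 °C → rt
Reagents that add atoms: sodium chlorite, [Na+].[O-]Cl=O
Why: Pinnick oxidation; buffered chlorite oxidises only the aldehyde, and the alkene scavenger keeps hypochlorous acid away from the electron‑rich rings.

Step 11
Reactants: 13 2-[(3R,4R)-5,7-dimethoxy-4-(4-methoxyphenyl)-2-oxo-3,4-dihydro-2H-chromen-3-yl]acetic acid
Product: 14 4-nitrophenyl 2-[(3R,4R)-5,7-dimethoxy-4-(4-methoxyphenyl)-2-oxo-3,4-dihydro-2H-chromen-3-yl]acetate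
Conditions: 4-nitrophenol, N,N'-dicyclohexylcarbodiimide, DMAP (cat.), CH2Cl2, 0 °C → rt
Reagents that add atoms: 4-nitrophenol, Oc1ccc(cc1)[N+](=O)[O-]
Why: Steglich esterification; it gives an aryl ester activated for acyl transfer to a carbene under neutral conditions that leave C3 untouched.

Step 12
Reactants: 15 1,2,3,4-tetramethoxybenzene
Product: 18 2,3,4,5-tetramethoxyphenol, via (2,3,4,5-tetramethoxyphenyl)lithium 16 (not isolated), via dimethyl (2,3,4,5-tetramethoxyphenyl)boronate 17 (not isolated)
Conditions: n-BuLi, TMEDA, THF, 0 °C; B(OMe)3, −78 °C → rt; AcOH, H2O2 (30 %), 0 °C → rt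
Reagents that add atoms: hydrogen peroxide, OO
Why: Methoxy‑directed ortho‑lithiation, borylation and oxidative conversion of C–B into C–O; the two ring positions that carry hydrogen are equivalent, so one phenol results.

Step 13
Reactants: 18 2,3,4,5-tetramethoxyphenol; 19 4-methoxybenzaldehyde
Product: 20 2,3,4,5-tetramethoxy-6-[(4-methoxyphenyl)(4-methylbenzenesulfonyl)methyl]phenol (racemic)
Conditions: 4-MeC6H4SO2H, TsOH·H2O (10 mol %), CH2Cl2, rt
Reagents that add atoms: 4-methylbenzenesulfinic acid, Cc1ccc(cc1)S(=O)O
Why: Acid‑mediated three‑component condensation (hydroxyalkylation of the only free ring position, then capture of the benzylic cation by sulfinate); the sulfone is a storable precursor of the quinone methide and its stereocentre is erased in step 14.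

Step 14
Reactants: 14 4-nitrophenyl 2-[(3R,4R)-5,7-dimethoxy-4-(4-methoxyphenyl)-2-oxo-3,4-dihydro-2H-chromen-3-yl]acetate; 20 2,3,4,5-tetramethoxy-6-[(4-methoxyphenyl)(4-methylbenzenesulfonyl)methyl]phenol
Product: 22 (3S,3'S,4R,4'R)-5,5',6',7,7',8'-hexamethoxy-4,4'-bis(4-methoxyphenyl)-3,3',4,4'-tetrahydro-2H,2'H-[3,3'-bichromene]-2,2'-dione (octamethyl ether of the target), via ring B ortho-quinone methide 21 (not isolated)
Conditions: (5aS,10bR)-N-mesityl aminoindanol-derived triazolium chloride (15 mol %), Cs2CO3, 4 Å MS, THF, rt
Reagents that add atoms: none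
Why: Carbene‑catalysed azolium enolate annulation (formal [4+2], Michael addition then lactonisation) with a quinone methide released in the flask; the Z enolate adds endo, so the C3' substituent and the C4' aryl group become cis, and the indane‑fused catalyst shields one enolate face to set 3'S,4'R (the antipodal salt is used if the sense proves opposite). The acyl azolium α‑hydrogens are far more acidic than C3–H, so the weak carbonate base should leave C3 intact.

Step 15
Reactants: 22 (3S,3'S,4R,4'R)-5,5',6',7,7',8'-hexamethoxy-4,4'-bis(4-methoxyphenyl)-3,3',4,4'-tetrahydro-2H,2'H-[3,3'-bichromene]-2,2'-dione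
Product: 23 (3S,3'S,4R,4'R)-5,5',6',7,7',8'-hexahydroxy-4,4'-bis(4-hydroxyphenyl)-3,3',4,4'-tetrahydro-2H,2'H-[3,3'-bichromene]-2,2'-dione
Conditions: BBr3 (excess), CH2Cl2, −78 °C → rt; degassed H2O, under argon
Reagents that add atoms: none
Why: Lewis acid demethylation of aryl methyl ethers by bromide attack on the boron‑bound methyl oxonium; the medium is acidic, so C3 and C3' are not enolised, and a lactone opened in passing should re‑close on acidic work‑up to the same six‑membered rings.

## Compound list

1 | 3,3-diethoxypropan-1-ol | CCOC(CCO)OCC | starting material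
2 | 3,3-diethoxypropanal | CCOC(CC=O)OCC | intermediate
3 | 2,2'-(4,4-diethoxybut-1-ene-1,1-diyl)bis(4,4,5,5-tetramethyl-1,3,2-dioxaborolane) | CCOC(CC=C(B1OC(C)(C)C(C)(C)O1)B1OC(C)(C)C(C)(C)O1)OCC | intermediate
4 | 1-bromo-4-methoxybenzene | COc1ccc(Br)cc1 | starting material
5 | (E)-2-[4,4-diethoxy-1-(4-methoxyphenyl)but-1-en-1-yl]-4,4,5,5-tetramethyl-1,3,2-dioxaborolane | CCOC(C/C=C(/c1ccc(OC)cc1)B1OC(C)(C)C(C)(C)O1)OCC | intermediate
6 | 3,5-dimethoxyphenol | COc1cc(O)cc(OC)c1 | starting material
7 | 2-iodo-3,5-dimethoxyphenol | COc1cc(O)c(I)c(OC)c1 | intermediate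
8 | (2-iodo-3,5-dimethoxyphenoxy)tri(propan-2-yl)silane | COc1cc(O[Si](C(C)C)(C(C)C)C(C)C)c(I)c(OC)c1 | intermediate
9 | (Z)-{2-[4,4-diethoxy-1-(4-methoxyphenyl)but-1-en-1-yl]-3,5-dimethoxyphenoxy}tri(propan-2-yl)silane | CCOC(C/C=C(/c1ccc(OC)cc1)c1c(OC)cc(OC)cc1O[Si](C(C)C)(C(C)C)C(C)C)OCC | intermediate
10 | (Z)-2-[4,4-diethoxy-1-(4-methoxyphenyl)but-1-en-1-yl]-3,5-dimethoxyphenol | COc1cc(O)c(c(OC)c1)/C(c1ccc(OC)cc1)=C\CC(OCC)OCC | intermediate
11 | (3R,4R)-3-(2,2-diethoxyethyl)-5,7-dimethoxy-4-(4-methoxyphenyl)-3,4-dihydro-2H-chromen-2-one | O=C1Oc2cc(OC)cc(OC)c2[C@@H](c2ccc(OC)cc2)[C@H]1CC(OCC)OCC | intermediate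
12 | 2-[(3R,4R)-5,7-dimethoxy-4-(4-methoxyphenyl)-2-oxo-3,4-dihydro-2H-chromen-3-yl]acetaldehyde | O=C1Oc2cc(OC)cc(OC)c2[C@@H](c2ccc(OC)cc2)[C@H]1CC=O | intermediate
13 | 2-[(3R,4R)-5,7-dimethoxy-4-(4-methoxyphenyl)-2-oxo-3,4-dihydro-2H-chromen-3-yl]acetic acid | O=C1Oc2cc(OC)cc(OC)c2[C@@H](c2ccc(OC)cc2)[C@H]1CC(=O)O | intermediate
14 | 4-nitrophenyl 2-[(3R,4R)-5,7-dimethoxy-4-(4-methoxyphenyl)-2-oxo-3,4-dihydro-2H-chromen-3-yl]acetate | O=C1Oc2cc(OC)cc(OC)c2[C@@H](c2ccc(OC)cc2)[C@H]1CC(=O)Oc1ccc(cc1)[N+](=O)[O-] | intermediate
15 | 1,2,3,4-tetramethoxybenzene | COc1ccc(OC)c(OC)c1OC | starting material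
16 | (2,3,4,5-tetramethoxyphenyl)lithium | [Li]c1cc(OC)c(OC)c(OC)c1OC | intermediate
17 | dimethyl (2,3,4,5-tetramethoxyphenyl)boronate | COB(OC)c1cc(OC)c(OC)c(OC)c1OC | intermediate
18 | 2,3,4,5-tetramethoxyphenol | COc1cc(O)c(OC)c(OC)c1OC | intermediate
19 | 4-methoxybenzaldehyde | COc1ccc(C=O)cc1 | starting material
20 | 2,3,4,5-tetramethoxy-6-[(4-methoxyphenyl)(4-methylbenzenesulfonyl)methyl]phenol (racemic) | COc1ccc(cc1)C(c1c(O)c(OC)c(OC)c(OC)c1OC)S(=O)(=O)c1ccc(C)cc1 | intermediate
21 | 2,3,4,5-tetramethoxy-6-[(4-methoxyphenyl)methylidene]cyclohexa-2,4-dien-1-one (exocyclic geometry not assigned) | COc1ccc(C=C2C(=O)C(OC)=C(OC)C(OC)=C2OC)cc1 | intermediate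
22 | (3S,3'S,4R,4'R)-5,5',6',7,7',8'-hexamethoxy-4,4'-bis(4-methoxyphenyl)-3,3',4,4'-tetrahydro-2H,2'H-[3,3'-bichromene]-2,2'-dione | O=C1Oc2cc(OC)cc(OC)c2[C@@H](c2ccc(OC)cc2)[C@H]1[C@H]1C(=O)Oc2c(OC)c(OC)c(OC)c(OC)c2[C@H]1c1ccc(OC)cc1 | intermediate
23 | (3S,3'S,4R,4'R)-5,5',6',7,7',8'-hexahydroxy-4,4'-bis(4-hydroxyphenyl)-3,3',4,4'-tetrahydro-2H,2'H-[3,3'-bichromene]-2,2'-dione | O=C1Oc2cc(O)cc(O)c2[C@@H](c2ccc(O)cc2)[C@H]1[C@H]1C(=O)Oc2c(O)c(O)c(O)c(O)c2[C@H]1c1ccc(O)cc1 | target

## Step count and least certain steps

Total: 15 steps. Longest linear sequence: 11 steps (steps 1, 2, 3, 6, 7, 8, 9, 10, 11, 14, 15).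

**Step 8 (key step, new method).** The most likely failure is reversible hydropalladation with palladium at the benzylic carbon C4. Rotation and β‑hydride elimination would then scramble the alkene geometry or move the double bond along the chain, eroding the cis relationship. The hindered trisubstituted alkene may also insert too slowly, and facial selection by the ligand may be poor.
Fallback (known chemistry, sets out from 6 and 19, returns at 13): 6, 19 and 4‑methylbenzenesulfinic acid are condensed under acid to the sulfone 3,5‑dimethoxy‑2‑[(4‑methoxyphenyl)(4‑methylbenzenesulfonyl)methyl]phenol F1. Commercial mono‑tert‑butyl succinate is esterified with 4‑nitrophenol and a carbodiimide to tert‑butyl 4‑nitrophenyl butanedioate F2. With the triazolium salt of step 14 and Cs2CO3, F1 releases 3,5‑dimethoxy‑6‑[(4‑methoxyphenyl)methylidene]cyclohexa‑2,4‑dien‑1‑one F3, which is captured by the azolium enolate of F2 to give tert‑butyl 2‑[(3R,4R)‑5,7‑dimethoxy‑4‑(4‑methoxyphenyl)‑2‑oxo‑3,4‑dihydro‑2H‑chromen‑3‑yl]acetate F4. Trifluoroacetic acid cleaves the tert‑butyl ester of F4 to 13. This bypasses steps 1 to 10.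

**Step 6.** Transmetalation of the hindered alkenyl boronate onto the di‑ortho‑substituted arylpalladium may be slow, so that protodeboronation of 5 and loss of the silyl group compete.
Fallback (sets out from 5 and 8, returns at 9): 5 is iododeboronated with retention (I2, NaOH) to 1‑[(Z)‑4,4‑diethoxy‑1‑iodobut‑1‑en‑1‑yl]‑4‑methoxybenzene F5. 8 is converted by iodine–magnesium exchange (iPrMgCl·LiCl) and ZnCl2 into [2,4‑dimethoxy‑6‑(triisopropylsilyloxy)phenyl]zinc chloride F6. A Negishi coupling of F5 with F6 (Pd2(dba)3, SPhos, THF) gives 9, with the hindered arene now as the more reactive zinc nucleophile.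

**Step 14.** The facial preference of the catalyst may be opposed by the existing C3 centre (mismatched pairing). Carbonate may also epimerise C3 over long reaction times, or the phenoxide of 20 may be acylated by 14 without the carbene.
Fallback (sets out from 12, returns at 22): 12 is α‑chlorinated (N‑chlorosuccinimide, L‑proline cat.) to 2‑chloro‑2‑[(3R,4R)‑5,7‑dimethoxy‑4‑(4‑methoxyphenyl)‑2‑oxo‑3,4‑dihydro‑2H‑chromen‑3‑yl]acetaldehyde F7, as a mixture at the chlorinated carbon. The same carbene converts F7 by internal redox into the azolium enolate, which is trapped by 21 generated from 20 to give 22. This approach needs no activated ester and no acyl transfer step.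

**Step 2.** The basic boryl carbanion may enolise the aldehyde or eliminate ethanol from it instead of adding.
Fallback (sets out from 2, returns at 3): dibromo‑olefination of 2 (CBr4, PPh3, Et3N) gives 4,4‑dibromo‑1,1‑diethoxybut‑3‑ene F8. Bromine–lithium exchange at low temperature (n‑BuLi), capture of the carbenoid by B2pin2 and 1,2‑boryl migration with loss of bromide then give 3.

**Step 4.** Iodination may occur partly at C4 or twice, giving a mixture that is hard to separate.
Fallback (sets out from 6, returns at 7): 6 is protected (MOMCl, iPr2NEt) as 1,3‑dimethoxy‑5‑(methoxymethoxy)benzene F9. Directed ortho‑lithiation between the methoxymethoxy and methoxy groups (n‑BuLi) and quenching with I2 gives 2‑iodo‑1,5‑dimethoxy‑3‑(methoxymethoxy)benzene F10. HCl in methanol removes the acetal to give 7; acid is harmless at this stage because no alkene is present.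

## Further compounds

F1 | step 8 | 3,5-dimethoxy-2-[(4-methoxyphenyl)(4-methylbenzenesulfonyl)methyl]phenol (racemic) | COc1ccc(cc1)C(c1c(O)cc(OC)cc1OC)S(=O)(=O)c1ccc(C)cc1
F2 | step 8 | tert-butyl 4-nitrophenyl butanedioate | CC(C)(C)OC(=O)CCC(=O)Oc1ccc(cc1)[N+](=O)[O-]
F3 | step 8 | 3,5-dimethoxy-6-[(4-methoxyphenyl)methylidene]cyclohexa-2,4-dien-1-one (exocyclic geometry not assigned) | COc1ccc(C=C2C(=O)C=C(OC)C=C2OC)cc1
F4 | step 8 | tert-butyl 2-[(3R,4R)-5,7-dimethoxy-4-(4-methoxyphenyl)-2-oxo-3,4-dihydro-2H-chromen-3-yl]acetate | O=C1Oc2cc(OC)cc(OC)c2[C@@H](c2ccc(OC)cc2)[C@H]1CC(=O)OC(C)(C)C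
F5 | step 6 | 1-[(Z)-4,4-diethoxy-1-iodobut-1-en-1-yl]-4-methoxybenzene | CCOC(C/C=C(/c1ccc(OC)cc1)I)OCC
F6 | step 6 | [2,4-dimethoxy-6-(triisopropylsilyloxy)phenyl]zinc chloride | COc1cc(O[Si](C(C)C)(C(C)C)C(C)C)c([Zn]Cl)c(OC)c1
F7 | step 14 | 2-chloro-2-[(3R,4R)-5,7-dimethoxy-4-(4-methoxyphenyl)-2-oxo-3,4-dihydro-2H-chromen-3-yl]acetaldehyde (mixture at the chlorinated carbon) | O=C1Oc2cc(OC)cc(OC)c2[C@@H](c2ccc(OC)cc2)[C@H]1C(Cl)C=O
F8 | step 2 | 4,4-dibromo-1,1-diethoxybut-3-ene | CCOC(CC=C(Br)Br)OCC
F9 | step 4 | 1,3-dimethoxy-5-(methoxymethoxy)benzene | COCOc1cc(OC)cc(OC)c1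
F10 | step 4 | 2-iodo-1,5-dimethoxy-3-(methoxymethoxy)benzene | COCOc1cc(OC)cc(OC)c1I
A1 | alternative 1 | (3S,3'S,4R,4'R)-5,5',6',7,7',8'-hexamethoxy-4,4'-bis(4-methoxyphenyl)-3,3',4,4'-tetrahydro-2H,2'H-[3,3'-bichromene]-2,2'-dione (same compound as 22) | O=C1Oc2cc(OC)cc(OC)c2[C@@H](c2ccc(OC)cc2)[C@H]1[C@H]1C(=O)Oc2c(OC)c(OC)c(OC)c(OC)c2[C@H]1c1ccc(OC)cc1
A2 | alternative 1 | 4-nitrophenyl 2-[(3R,4R)-5,6,7,8-tetramethoxy-4-(4-methoxyphenyl)-2-oxo-3,4-dihydro-2H-chromen-3-yl]acetate | O=C(C[C@H]1C(=O)Oc2c(OC)c(OC)c(OC)c(OC)c2[C@H]1c1ccc(OC)cc1)Oc1ccc(cc1)[N+](=O)[O-]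
A3 | alternative 1 | 3,5-dimethoxy-2-[(4-methoxyphenyl)(4-methylbenzenesulfonyl)methyl]phenol (racemic; same compound as F1) | COc1ccc(cc1)C(c1c(O)cc(OC)cc1OC)S(=O)(=O)c1ccc(C)cc1
A4 | alternative 1 | 3,5-dimethoxy-6-[(4-methoxyphenyl)methylidene]cyclohexa-2,4-dien-1-one (same compound as F3) | COc1ccc(C=C2C(=O)C=C(OC)C=C2OC)cc1
A5 | alternative 2 | trimethyl (3R)-3-(2,4-diethoxy-6-hydroxyphenyl)-3-(4-methoxyphenyl)propane-1,2,2-tricarboxylate | CCOc1cc(OCC)cc(O)c1[C@@H](c1ccc(OC)cc1)C(C(=O)OC)(C(=O)OC)CC(=O)OC
A6 | alternative 2 | trimethyl (3R)-5-ethoxy-3-(4-methoxyphenyl)pent-4-yne-1,2,2-tricarboxylate | CCOC#C[C@@H](c1ccc(OC)cc1)C(C(=O)OC)(C(=O)OC)CC(=O)OC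
A7 | alternative 2 | 3-ethoxycyclobut-2-en-1-one | CCOC1=CC(=O)C1
A8 | alternative 3 | (3aR,4R,9aS)-6,7-dimethoxy-4-(4-methoxyphenyl)-2,3,3a,9a-tetrahydro-4H-furo[2,3-b]chromene-5,8-diol | C1CO[C@H]2Oc3c(O)c(OC)c(OC)c(O)c3[C@H]([C@@H]12)c1ccc(OC)cc1
A9 | alternative 3 | 4-hydroxy-2,3-dimethoxy-4-[(3aR,4R,7aS)-4-(4-methoxyphenyl)-3,3a,4,7a-tetrahydro-2H-furo[2,3-b]pyran-6-yl]cyclobut-2-en-1-one (carbinol configuration immaterial) | C1CO[C@H]2OC(=C[C@H]([C@@H]12)c1ccc(OC)cc1)C1(O)C(=O)C(OC)=C1OC
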